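The runs were generated by integration for an exercise.

The ratio I started from was one of times: the red run reached 34.1% of left-handed product at 12.0 min and the violet run reached 33.8% at 3.00 min, readings equal within their scatter, so as read from these readings violet's time to that level was shorter by a factor of 4.00, though its catalyst charge was larger by a factor of 2.21. That looked like a dead band, and subtracting the impurity from each catalyst charge gives a ratio of 3.93, which lies close to the ratio read, so I took it that each impurity removes one catalyst for good, a fraction of 58.8% of the charge in red and 26.7% in violet.

| flask | left-handed substrate | right-handed substrate | reagent | free catalyst | impurity | remark |
|---|---|---|---|---|---|---|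
| red | 1 M | 1 M | 1.2 M | 3.4 mM | 2 mM | run made earlier |
| violet | 1 M | 1 M | 1.2 M | 7.5 mM | 2 mM | run made earlier |
| flask | 1.0 M | 1.0 M | 1.20 M | 5.0 mM | 2.0 mM |  |

- red (time / min: left-handed product / %): 1.00: 6.9; 2.00: 11.5; 5.00: 21.8; 12.0: 34.1
- violet (time / min: left-handed product / %): 3.00: 33.8; 6.00: 40.2; 10.0: 42.4; 12.0: 42.6

(each reading ± 0.5 percentage points)

- apparent order in reagent when 20% of the left-handed substrate and right-handed substrate together are converted (percent change of the rate of making left-handed product for one percent more reagent charged)
- apparent order in free catalyst when 20% of the left-handed substrate and right-handed substrate together are converted (percent change of the rate of making left-handed product for one percent more free catalyst charged)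

- free catalyst is single-handed; left-handed substrate and right-handed substrate are mirror images of each other, charged as a racemate, each of them at the stated concentration
- no earlier run changes the charge of reagent; that part of a forecast is a guess

My decision was to charge the next flask with 5.0 mM of catalyst, bracketed by the two runs, and to keep reagent at 1.20 M, because no earlier run varied it and I could offer no measured order for it. In this flask the impurity should claim 40.0% of the catalyst. I therefore reckoned the leverage of the impurity, the catalyst charged over the catalyst left working, as 1.67, and, taking the rate at a fixed conversion and a fixed impurity charge to go with the catalyst left working, that is my apparent order in catalyst at 20% conversion. Working catalyst should also make this flask 2.14 times as fast as red.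

The forecast stood at 0.8 for reagent and 1.62 for catalyst, with the rate “first order in catalyst minus 2 mM”.

The simulation gave 1.4 for reagent and 1.7 for catalyst.

    free catalyst + left-handed substrate ⇌ catalyst intermediate A (K = 1.20 /M, k = 34.0 /M/s)
    free catalyst + impurity → spent catalyst (k = 7820 /M/s)
    reagent + catalyst intermediate A → free catalyst + left-handed product (k = 3.44 /M/s)
    reagent + catalyst intermediate B → free catalyst + right-handed product (k = 1.39 /M/s)
    free catalyst + right-handed substrate ⇌ catalyst intermediate B (K = 0.550 /M, k = 111 /M/s)

By 1.00 min in the new flask the path from free catalyst and impurity had left the impurity at 0% of its charge and spent catalyst at 40.0% of the catalyst charged, the share behind the leverage of 1.67, and that flask then held 12.2% of left-handed product, a little more than the 11.5% read in red at 2.00 min, against my factor of 2.14. The working catalyst of the new flask then went on turning over through both intermediates, and by 10.0 min reagent there stood at 12.7% of its charge, with left-handed product at 39.3% and right-handed product at 13.1%.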